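## Retrosynthetic overview

1. The E-alkene is cut by cross-metathesis into a vinyl lactone (ring, carbinol and methoxy carbons) and (2R,3R)-pent-4-ene-2,3-diyl diacetate, made in three steps from the L-threonine-derived dioxolane ester.
2. The vinyl lactone comes from substrate-controlled (Z)-γ-methoxyallylboration of (2S)-6-oxo-3,6-dihydro-2H-pyran-2-carbaldehyde with an achiral pinacol boronate, which sets the hydroxy- and methoxy-bearing carbons in one step.
3. That aldehyde comes from periodic acid excision of the dioxolane of the lactone, itself the oxidation product of a 2-methoxy-5,6-dihydro-2H-pyran.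
4. The dihydropyran comes from a hetero-Diels–Alder [4+2] of (R)-glyceraldehyde acetonide with (E)-1-methoxybutadiene; the D-mannitol-derived centre sets the ring stereocentre.
5. Ring order: the pyranone is the only ring and is formed first; all later steps are side-chain work.

Assumption: the five starting materials are bought (the glyceraldehyde acetonide traces to D-mannitol, the dioxolane ester to L-threonine), and a 15–20 kbar press is available for step 1.

## Route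

Step 1
Reactants: 1 (R)-2,3-O-isopropylideneglyceraldehyde; 2 (E)-1-methoxybuta-1,3-diene
Product: 3 (2R,6S)-6-[(4R)-2,2-dimethyl-1,3-dioxolan-4-yl]-2-methoxy-5,6-dihydro-2H-pyran
Conditions: Eu(fod)3 (2 mol %), Et2O, 15–20 kbar, 50 °C, 20 h
Reagents that add atoms: none
Why: Eu(fod)3-catalysed hetero-Diels–Alder [4+2] cycloaddition closes the dihydropyran ring; endo approach gives the 2,6-cis acetal, and attack anti to the dioxolane C–O bond (Felkin–Anh, non-chelated acetonide) sets C6 as S under control of the bought centre.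

Step 2
Reactants: 3 (2R,6S)-6-[(4R)-2,2-dimethyl-1,3-dioxolan-4-yl]-2-methoxy-5,6-dihydro-2H-pyran
Product: 5 (6S)-6-[(4R)-2,2-dimethyl-1,3-dioxolan-4-yl]-5,6-dihydro-2H-pyran-2-one, via lactol 4 (not isolated)
Conditions: CrO3, H2SO4, H2O, acetone, 0 °C, 30 min
Reagents that add atoms: water, O
Why: Jones-type oxidation, in which the allylic methyl acetal is hydrolysed in situ to the lactol and chromic acid oxidises it to the α,β-unsaturated δ-lactone; acetone as solvent keeps the isopropylidene acetal on, and C6 is untouched.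

Step 3
Reactants: 5 (6S)-6-[(4R)-2,2-dimethyl-1,3-dioxolan-4-yl]-5,6-dihydro-2H-pyran-2-one
Product: 7 (2S)-6-oxo-3,6-dihydro-2H-pyran-2-carbaldehyde, via diol 6 (not isolated)
Conditions: H5IO6 (1.3 equiv), EtOAc, rt, 3 h; filter through SiO2, use crude at once
Reagents that add atoms: none
Why: One-pot acetonide hydrolysis and Malaprade glycol cleavage by periodic acid turns the dioxolane carbon into the formyl group under non-basic conditions, so the α-acyloxy aldehyde is not epimerised.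

Step 4
Reactants: 8 allyl methyl ether; 9 2-isopropoxy-4,4,5,5-tetramethyl-1,3,2-dioxaborolane
Product: 12 2-[(2Z)-3-methoxyprop-2-en-1-yl]-4,4,5,5-tetramethyl-1,3,2-dioxaborolane, via methoxyallyllithium 10 (not isolated), via borate ate complex 11 (not isolated)
Conditions: sec-BuLi, THF, −78 °C; then 9, −78 °C; then HCl in Et2O, −78 °C → rt
Reagents that add atoms: none
Why: α-Lithiation of the allyl ether gives the O-chelated (Z)-allyllithium, which is borylated at the γ-carbon and released from the ate complex by acid (Hoffmann–Wuts synthesis of (Z)-γ-alkoxyallylboronates), so the Z geometry is fixed.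

Step 5
Reactants: 7 (2S)-6-oxo-3,6-dihydro-2H-pyran-2-carbaldehyde; 12 2-[(2Z)-3-methoxyprop-2-en-1-yl]-4,4,5,5-tetramethyl-1,3,2-dioxaborolane
Product: 14 (6S)-6-[(1S,2S)-1-hydroxy-2-methoxybut-3-en-1-yl]-5,6-dihydro-2H-pyran-2-one, via pinacol borate ester 13 (not isolated)
Conditions: 12 (2 equiv), 4 Å MS, CH2Cl2, rt, 48 h; then H2O
Reagents that add atoms: none
Why: Hoffmann-type allylboration through a closed chair (Zimmerman–Traxler) transition state, in which the Z enol ether gives the syn hydroxy/methoxy pair and attack anti to the ring C–O bond (Felkin–Anh/Cornforth, reinforced for Z reagents) sets both new centres as S; the neutral reagent spares the lactone.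

Step 6
Reactants: 15 methyl (4S,5R)-2,2,5-trimethyl-1,3-dioxolane-4-carboxylate
Product: 17 (4R,5R)-4-ethenyl-2,2,5-trimethyl-1,3-dioxolane, via aldehyde 16 (not isolated)
Conditions: i-Bu2AlH (1.1 equiv), CH2Cl2, −78 °C; then Ph3P=CH2 (from Ph3PCH3Br, KOtBu), THF, −78 °C → rt
Reagents that add atoms: methyltriphenylphosphonium bromide, C[P+](c1ccccc1)(c1ccccc1)c1ccccc1.[Br-]
Why: Partial ester reduction to the aluminium hemiacetal followed by in situ Wittig methylenation avoids isolating the volatile α-alkoxy aldehyde; both stereocentres are those of L-threonine, and the trans-dioxolane has no more stable epimer to drift to.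

Step 7
Reactants: 17 (4R,5R)-4-ethenyl-2,2,5-trimethyl-1,3-dioxolane
Product: 18 (2R,3R)-pent-4-ene-2,3-diol
Conditions: Dowex 50W-X8 (H+ form), MeOH–H2O 9:1, 40 °C
Reagents that add atoms: none
Why: Acid-catalysed acetal hydrolysis on a filterable resin frees the syn diol without touching either stereocentre.

Step 8
Reactants: 18 (2R,3R)-pent-4-ene-2,3-diol
Product: 19 (2R,3R)-pent-4-ene-2,3-diyl diacetate
Conditions: Ac2O, pyridine, DMAP (cat.), CH2Cl2, 0 °C → rt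
Reagents that add atoms: acetic anhydride, CC(=O)OC(C)=O
Why: DMAP-catalysed acylation esterifies both secondary alcohols with retention.

Step 9
Reactants: 14 (6S)-6-[(1S,2S)-1-hydroxy-2-methoxybut-3-en-1-yl]-5,6-dihydro-2H-pyran-2-one; 19 (2R,3R)-pent-4-ene-2,3-diyl diacetate
Product: 20 (2R,3R,4E,6S,7S)-7-hydroxy-6-methoxy-7-[(2S)-6-oxo-3,6-dihydro-2H-pyran-2-yl]hept-4-ene-2,3-diyl diacetate
Conditions: 19 (3 equiv), second-generation Hoveyda–Grubbs catalyst RuCl2(H2IMes)(=CH-C6H4-2-OiPr) (10 mol %), CH2Cl2, 40 °C, Ar sparge, 24 h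
Reagents that add atoms: none
Why: Olefin cross-metathesis between two slowly homodimerising allylic-oxygenated terminal alkenes, with the cheap partner in excess, gives the E-disubstituted alkene under thermodynamic control; the conjugated ring alkene, free hydroxyl, acetates and all stereocentres are untouched.

## Compound list

1 | (R)-2,3-O-isopropylideneglyceraldehyde [(4R)-2,2-dimethyl-1,3-dioxolane-4-carbaldehyde] | O=C[C@H]1COC(C)(C)O1 | starting material
2 | (E)-1-methoxybuta-1,3-diene | CO/C=C/C=C | starting material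
3 | (2R,6S)-6-[(4R)-2,2-dimethyl-1,3-dioxolan-4-yl]-2-methoxy-5,6-dihydro-2H-pyran | CC1(C)OC[C@@H](O1)[C@@H]2CC=C[C@H](OC)O2 | intermediate
4 | (6S)-6-[(4R)-2,2-dimethyl-1,3-dioxolan-4-yl]-5,6-dihydro-2H-pyran-2-ol (lactol, anomer mixture) | CC1(C)OC[C@@H](O1)[C@@H]2CC=CC(O)O2 | intermediate
5 | (6S)-6-[(4R)-2,2-dimethyl-1,3-dioxolan-4-yl]-5,6-dihydro-2H-pyran-2-one | CC1(C)OC[C@@H](O1)[C@@H]2CC=CC(=O)O2 | intermediate
6 | (6S)-6-[(1R)-1,2-dihydroxyethyl]-5,6-dihydro-2H-pyran-2-one | OC[C@@H](O)[C@@H]1CC=CC(=O)O1 | intermediate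
7 | (2S)-6-oxo-3,6-dihydro-2H-pyran-2-carbaldehyde | O=C[C@@H]1CC=CC(=O)O1 | intermediate
8 | allyl methyl ether (3-methoxyprop-1-ene) | COCC=C | starting material
9 | 2-isopropoxy-4,4,5,5-tetramethyl-1,3,2-dioxaborolane | CC(C)OB1OC(C)(C)C(C)(C)O1 | starting material
10 | (Z)-3-methoxyallyllithium (O-chelated) | CO/C=C\C[Li] | intermediate
11 | lithium isopropoxy[(Z)-3-methoxyallyl](pinacolato)borate | [Li+].CO/C=C\C[B-]1(OC(C)C)OC(C)(C)C(C)(C)O1 | intermediate
12 | 2-[(2Z)-3-methoxyprop-2-en-1-yl]-4,4,5,5-tetramethyl-1,3,2-dioxaborolane | CO/C=C\CB1OC(C)(C)C(C)(C)O1 | intermediate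
13 | 2-{[(1S,2S)-2-methoxy-1-[(2S)-6-oxo-3,6-dihydro-2H-pyran-2-yl]but-3-en-1-yl]oxy}-4,4,5,5-tetramethyl-1,3,2-dioxaborolane (pinacol borate ester of 14) | CO[C@@H](C=C)[C@@H](OB1OC(C)(C)C(C)(C)O1)[C@@H]2CC=CC(=O)O2 | intermediate
14 | (6S)-6-[(1S,2S)-1-hydroxy-2-methoxybut-3-en-1-yl]-5,6-dihydro-2H-pyran-2-one | CO[C@@H](C=C)[C@@H](O)[C@@H]1CC=CC(=O)O1 | intermediate
15 | methyl (4S,5R)-2,2,5-trimethyl-1,3-dioxolane-4-carboxylate | COC(=O)[C@H]1OC(C)(C)O[C@@H]1C | starting material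
16 | (4S,5R)-2,2,5-trimethyl-1,3-dioxolane-4-carbaldehyde | O=C[C@H]1OC(C)(C)O[C@@H]1C | intermediate
17 | (4R,5R)-4-ethenyl-2,2,5-trimethyl-1,3-dioxolane | C=C[C@H]1OC(C)(C)O[C@@H]1C | intermediate
18 | (2R,3R)-pent-4-ene-2,3-diol | C=C[C@@H](O)[C@@H](C)O | intermediate
19 | (2R,3R)-pent-4-ene-2,3-diyl diacetate | C=C[C@@H](OC(C)=O)[C@@H](C)OC(C)=O | intermediate
20 | (2R,3R,4E,6S,7S)-7-hydroxy-6-methoxy-7-[(2S)-6-oxo-3,6-dihydro-2H-pyran-2-yl]hept-4-ene-2,3-diyl diacetate | CO[C@@H](/C=C/[C@@H](OC(C)=O)[C@@H](C)OC(C)=O)[C@@H](O)[C@@H]1CC=CC(=O)O1 | target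

## Step count and risks

Total steps: 9. Longest linear sequence: 5 (steps 1, 2, 3, 5, 9).

**Step 1 (high-pressure hetero-Diels–Alder).** The risks are conversion and facial/endo selectivity, and the need for a press. The fallback keeps the [4+2] logic but uses a more reactive diene at ambient pressure; it sets out from 1 and returns at 5, costing two extra steps. ZnCl2-mediated cyclocondensation of 1 with trans-1-methoxy-3-(trimethylsilyloxy)buta-1,3-diene in THF gives the silyl enol ether cycloadduct (2R,6S)-6-[(4R)-2,2-dimethyl-1,3-dioxolan-4-yl]-2-methoxy-4-[(trimethylsilyl)oxy]-5,6-dihydro-2H-pyran F1. CF3CO2H converts it into (2S)-2-[(4R)-2,2-dimethyl-1,3-dioxolan-4-yl]-2,3-dihydro-4H-pyran-4-one F2, with the same anti facial sense. Reduction with NaBH4/CeCl3·7H2O in MeOH at −78 °C gives the cis allylic alcohol (2S,4S)-2-[(4R)-2,2-dimethyl-1,3-dioxolan-4-yl]-3,4-dihydro-2H-pyran-4-ol F3. PPTS-catalysed Ferrier-type allylic transposition with methanol in CH2Cl2 gives the trans acetal (2S,6S)-6-[(4R)-2,2-dimethyl-1,3-dioxolan-4-yl]-2-methoxy-5,6-dihydro-2H-pyran F4, the C2 epimer of 3. The conditions of step 2 oxidise F4 to 5.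

**Step 5 (allylboration of the fragile aldehyde 7).** The risks are hydration or epimerisation of 7 and an untested facial preference. The fallback inverts the order: the allylboration is run on a robust aldehyde and the ring is closed afterwards. It sets out from 12 (and 2) and returns at 14. Boronate 12 adds to bought (S)-2,3-O-isopropylideneglyceraldehyde F5 (from L-ascorbic acid) and gives, via the pinacol borate 2-{[(1R,2S)-1-[(4S)-2,2-dimethyl-1,3-dioxolan-4-yl]-2-methoxybut-3-en-1-yl]oxy}-4,4,5,5-tetramethyl-1,3,2-dioxaborolane F6, the anti,syn alcohol (1R,2S)-1-[(4S)-2,2-dimethyl-1,3-dioxolan-4-yl]-2-methoxybut-3-en-1-ol F7. TBSOTf/2,6-lutidine gives tert-butyl{[(1R,2S)-1-[(4S)-2,2-dimethyl-1,3-dioxolan-4-yl]-2-methoxybut-3-en-1-yl]oxy}dimethylsilane F8. H5IO6 in EtOAc gives (2R,3S)-2-[(tert-butyldimethylsilyl)oxy]-3-methoxypent-4-enal F9. Hetero-Diels–Alder with 2 under the conditions of step 1 (Felkin attack anti to the silyloxy group) gives tert-butyl{[(1S,2S)-2-methoxy-1-[(2S,6R)-6-methoxy-3,6-dihydro-2H-pyran-2-yl]but-3-en-1-yl]oxy}dimethylsilane F10. CrO3/H2SO4 in acetone gives (6S)-6-[(1S,2S)-1-[(tert-butyldimethylsilyl)oxy]-2-methoxybut-3-en-1-yl]-5,6-dihydro-2H-pyran-2-one F11, and HF·pyridine returns 14.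

**Step 9 (late cross-metathesis).** The risks are a hindered allylic ether next to a free hydroxyl, homodimer formation, and the lactone being present. The fallback runs the metathesis on the acyclic alcohol before the ring exists. It sets out from 19 and from 12 (through alcohol F7 of the preceding fallback) and returns at 20. F7 and 19 with the same ruthenium catalyst give (2R,3R,4E,6S,7R)-7-[(4S)-2,2-dimethyl-1,3-dioxolan-4-yl]-7-hydroxy-6-methoxyhept-4-ene-2,3-diyl diacetate F12. TBSOTf/2,6-lutidine gives its silyl ether (2R,3R,4E,6S,7R)-7-[(tert-butyldimethylsilyl)oxy]-7-[(4S)-2,2-dimethyl-1,3-dioxolan-4-yl]-6-methoxyhept-4-ene-2,3-diyl diacetate F13. H5IO6 gives (2R,3R,4E,6S,7R)-7-[(tert-butyldimethylsilyl)oxy]-6-methoxy-8-oxooct-4-ene-2,3-diyl diacetate F14. Hetero-Diels–Alder with 2 as in step 1 gives (2R,3R,4E,6S,7S)-7-[(tert-butyldimethylsilyl)oxy]-6-methoxy-7-[(2S,6R)-6-methoxy-3,6-dihydro-2H-pyran-2-yl]hept-4-ene-2,3-diyl diacetate F15. CrO3/H2SO4 in acetone gives (2R,3R,4E,6S,7S)-7-[(tert-butyldimethylsilyl)oxy]-6-methoxy-7-[(2S)-6-oxo-3,6-dihydro-2H-pyran-2-yl]hept-4-ene-2,3-diyl diacetate F16, and HF·pyridine gives 20.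

Further compounds
F1 | step 1 | (2R,6S)-6-[(4R)-2,2-dimethyl-1,3-dioxolan-4-yl]-2-methoxy-4-[(trimethylsilyl)oxy]-5,6-dihydro-2H-pyran | CC1(C)OC[C@@H](O1)[C@@H]2CC(O[Si](C)(C)C)=C[C@H](OC)O2
F2 | step 1 | (2S)-2-[(4R)-2,2-dimethyl-1,3-dioxolan-4-yl]-2,3-dihydro-4H-pyran-4-one | CC1(C)OC[C@@H](O1)[C@@H]2CC(=O)C=CO2
F3 | step 1 | (2S,4S)-2-[(4R)-2,2-dimethyl-1,3-dioxolan-4-yl]-3,4-dihydro-2H-pyran-4-ol | CC1(C)OC[C@@H](O1)[C@@H]2C[C@H](O)C=CO2
F4 | step 1 | (2S,6S)-6-[(4R)-2,2-dimethyl-1,3-dioxolan-4-yl]-2-methoxy-5,6-dihydro-2H-pyran | CC1(C)OC[C@@H](O1)[C@@H]2CC=C[C@@H](OC)O2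
F5 | step 5 | (S)-2,3-O-isopropylideneglyceraldehyde (bought) | O=C[C@@H]1COC(C)(C)O1
F6 | step 5 | 2-{[(1R,2S)-1-[(4S)-2,2-dimethyl-1,3-dioxolan-4-yl]-2-methoxybut-3-en-1-yl]oxy}-4,4,5,5-tetramethyl-1,3,2-dioxaborolane | CO[C@@H](C=C)[C@@H](OB1OC(C)(C)C(C)(C)O1)[C@@H]2COC(C)(C)O2
F7 | step 5 | (1R,2S)-1-[(4S)-2,2-dimethyl-1,3-dioxolan-4-yl]-2-methoxybut-3-en-1-ol | CO[C@@H](C=C)[C@@H](O)[C@@H]1COC(C)(C)O1
F8 | step 5 | tert-butyl{[(1R,2S)-1-[(4S)-2,2-dimethyl-1,3-dioxolan-4-yl]-2-methoxybut-3-en-1-yl]oxy}dimethylsilane | CO[C@@H](C=C)[C@@H](O[Si](C)(C)C(C)(C)C)[C@@H]1COC(C)(C)O1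
F9 | step 5 | (2R,3S)-2-[(tert-butyldimethylsilyl)oxy]-3-methoxypent-4-enal | CO[C@@H](C=C)[C@@H](O[Si](C)(C)C(C)(C)C)C=O
F10 | step 5 | tert-butyl{[(1S,2S)-2-methoxy-1-[(2S,6R)-6-methoxy-3,6-dihydro-2H-pyran-2-yl]but-3-en-1-yl]oxy}dimethylsilane | CO[C@@H](C=C)[C@@H](O[Si](C)(C)C(C)(C)C)[C@@H]1CC=C[C@H](OC)O1
F11 | step 5 | (6S)-6-[(1S,2S)-1-[(tert-butyldimethylsilyl)oxy]-2-methoxybut-3-en-1-yl]-5,6-dihydro-2H-pyran-2-one | CO[C@@H](C=C)[C@@H](O[Si](C)(C)C(C)(C)C)[C@@H]1CC=CC(=O)O1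
F12 | step 9 | (2R,3R,4E,6S,7R)-7-[(4S)-2,2-dimethyl-1,3-dioxolan-4-yl]-7-hydroxy-6-methoxyhept-4-ene-2,3-diyl diacetate | CO[C@@H](/C=C/[C@@H](OC(C)=O)[C@@H](C)OC(C)=O)[C@@H](O)[C@@H]1COC(C)(C)O1
F13 | step 9 | (2R,3R,4E,6S,7R)-7-[(tert-butyldimethylsilyl)oxy]-7-[(4S)-2,2-dimethyl-1,3-dioxolan-4-yl]-6-methoxyhept-4-ene-2,3-diyl diacetate | CO[C@@H](/C=C/[C@@H](OC(C)=O)[C@@H](C)OC(C)=O)[C@@H](O[Si](C)(C)C(C)(C)C)[C@@H]1COC(C)(C)O1
F14 | step 9 | (2R,3R,4E,6S,7R)-7-[(tert-butyldimethylsilyl)oxy]-6-methoxy-8-oxooct-4-ene-2,3-diyl diacetate | CO[C@@H](/C=C/[C@@H](OC(C)=O)[C@@H](C)OC(C)=O)[C@@H](O[Si](C)(C)C(C)(C)C)C=O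
F15 | step 9 | (2R,3R,4E,6S,7S)-7-[(tert-butyldimethylsilyl)oxy]-6-methoxy-7-[(2S,6R)-6-methoxy-3,6-dihydro-2H-pyran-2-yl]hept-4-ene-2,3-diyl diacetate | CO[C@@H](/C=C/[C@@H](OC(C)=O)[C@@H](C)OC(C)=O)[C@@H](O[Si](C)(C)C(C)(C)C)[C@@H]1CC=C[C@H](OC)O1
F16 | step 9 | (2R,3R,4E,6S,7S)-7-[(tert-butyldimethylsilyl)oxy]-6-methoxy-7-[(2S)-6-oxo-3,6-dihydro-2H-pyran-2-yl]hept-4-ene-2,3-diyl diacetate | CO[C@@H](/C=C/[C@@H](OC(C)=O)[C@@H](C)OC(C)=O)[C@@H](O[Si](C)(C)C(C)(C)C)[C@@H]1CC=CC(=O)O1
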